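**Retrosynthetic overview**
1. Last bond: the C(sp2)–C(sp3) bond between the CH of the E-trisubstituted alkene and the CH2CH2 arm of the oxirane. It is made by nickel-catalysed radical cross-electrophile coupling of an E-alkenyl iodide (C16 left half) with a 2-(oxiranyl)ethyl iodide (C17 right half), with the epoxide already in place.
2. The oxirane, the only ring, is closed one step earlier on the right half by hydroxyl-directed asymmetric epoxidation of an E-homoallylic alcohol, so the other alkenes do not compete.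
3. Both E-trisubstituted alkenes come from terminal alkynes by Zr-catalysed methylalumination (iodine quench on the left, ethylene oxide quench on the right).
4. Each CH(CH3)–C(=CH2) unit comes from (R)- or (S)-α-methyl-γ-butyrolactone (Ru–BINAP hydrogenation of α-methylene-γ-butyrolactone): organolithium opening, Wittig methylenation in the same flask, then OH → I → acetylide.

Assumption: in steps 1, 4 and 13 the face is fixed by the ligand antipode; the antipodes written are those taken to give the configurations drawn, and the mirror-image ligand is used if calibration shows the opposite sense.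

**Step 1**
Reactants: 1 3-methylideneoxolan-2-one (α-methylene-γ-butyrolactone)
Product: 2 (3S)-3-methyloxolan-2-one
Conditions: H2 (100 atm), Ru(OAc)2[(R)-BINAP] (0.5 mol %), CH2Cl2, 50 °C
Reagents that add atoms: none
Why: Ru–BINAP asymmetric hydrogenation of the exocyclic α-methylene lactone; carbonyl-directed hydride delivery to one alkene face sets the (S) methyl centre of the left terminus.

**Step 2**
Reactants: 2 (3S)-3-methyloxolan-2-one
Product: 4 (3S)-3,4-dimethylpent-4-en-1-ol, via keto alkoxide 3 (not isolated)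
Conditions: MeLi (1.05 equiv), THF, −78 °C; then Ph3P=CH2 (from Ph3PCH3Br, KHMDS), −78 → 23 °C
Reagents that add atoms: methyllithium, [Li]C; methylidenetriphenylphosphorane, C=P(c1ccccc1)(c1ccccc1)c1ccccc1
Why: Organolithium mono-addition to the lactone stops at the lactolate at −78 °C, and its ring-opened keto alkoxide undergoes Wittig methylenation in the same flask; the stereocentre is not a reacting atom and stays (S).

**Step 3**
Reactants: 4 (3S)-3,4-dimethylpent-4-en-1-ol
Product: 5 (3S)-5-iodo-2,3-dimethylpent-1-ene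
Conditions: I2, PPh3, imidazole, CH2Cl2, 0 °C
Reagents that add atoms: iodine, II
Why: Appel iodination of a primary alcohol under buffered conditions leaves the 1,1-disubstituted alkene and the stereocentre untouched.

**Step 4**
Reactants: 1 3-methylideneoxolan-2-one
Product: 6 (3R)-3-methyloxolan-2-one
Conditions: H2 (100 atm), Ru(OAc)2[(S)-BINAP] (0.5 mol %), CH2Cl2, 50 °C
Reagents that add atoms: none
Why: The same Ru–BINAP asymmetric hydrogenation with the antipodal ligand sets the (R) methyl centre used for both inner stereocentres.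

**Step 5**
Reactants: 5 (3S)-5-iodo-2,3-dimethylpent-1-ene; 6 (3R)-3-methyloxolan-2-one
Product: 9 (3R,7S)-3,7,8-trimethyl-4-methylidenenon-8-en-1-ol, via organolithium 7 (not isolated), via keto alkoxide 8 (not isolated)
Conditions: t-BuLi (2.0 equiv), Et2O–pentane, −78 °C; then 6, THF, −78 °C; then Ph3P=CH2 (from Ph3PCH3Br, KHMDS), −78 → 23 °C
Reagents that add atoms: methylidenetriphenylphosphorane, C=P(c1ccccc1)(c1ccccc1)c1ccccc1
Why: Lithium–iodine exchange gives a primary alkyllithium that adds once to the lactone, and Wittig methylenation of the resulting keto alkoxide installs the 1,1-disubstituted alkene; both stereocentres are carried in from 5 and 6.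

**Step 6**
Reactants: 9 (3R,7S)-3,7,8-trimethyl-4-methylidenenon-8-en-1-ol
Product: 10 (3S,7R)-9-iodo-2,3,7-trimethyl-6-methylidenenon-1-ene
Conditions: I2, PPh3, imidazole, CH2Cl2, 0 °C
Reagents that add atoms: iodine, II
Why: Appel iodination of the primary alcohol; no stereocentre is involved.

**Step 7**
Reactants: 10 (3S,7R)-9-iodo-2,3,7-trimethyl-6-methylidenenon-1-ene; 11 lithium acetylide–ethylenediamine complex
Product: 12 (3S,7R)-2,3,7-trimethyl-6-methylideneundec-1-en-10-yne
Conditions: DMSO, 23 °C
Reagents that add atoms: none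
Why: SN2 alkylation of lithium acetylide by an unhindered primary iodide gives the terminal alkyne.

**Step 8**
Reactants: 12 (3S,7R)-2,3,7-trimethyl-6-methylideneundec-1-en-10-yne
Product: 14 (1E,5R,9S)-1-iodo-2,5,9,10-tetramethyl-6-methylideneundeca-1,10-diene, via alkenyldimethylalane 13 (not isolated)
Conditions: AlMe3 (2.5 equiv), Cp2ZrCl2 (25 mol %), CH2Cl2, 0 → 23 °C; then I2, THF, −30 °C
Reagents that add atoms: trimethylaluminium, C[Al](C)C; iodine, II
Why: Zirconium-catalysed methylalumination (Negishi carboalumination) adds Me and Al syn across the terminal alkyne with Me on the internal carbon, and iodinolysis with retention gives the E-alkenyl iodide; the 1,1-disubstituted alkenes do not react.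

**Step 9**
Reactants: 15 5-bromo-2-methylpent-2-ene; 6 (3R)-3-methyloxolan-2-one
Product: 18 (3R)-3,8-dimethyl-4-methylidenenon-7-en-1-ol, via homoprenyllithium 16 (not isolated), via keto alkoxide 17 (not isolated)
Conditions: Li (1 % Na), Et2O, −10 °C; then 6, THF, −78 °C; then Ph3P=CH2 (from Ph3PCH3Br, KHMDS), −78 → 23 °C
Reagents that add atoms: methylidenetriphenylphosphorane, C=P(c1ccccc1)(c1ccccc1)c1ccccc1
Why: Reductive lithiation, mono-addition to the lactone and in-flask Wittig methylenation as in step 5; the (R) centre comes from 6.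

**Step 10**
Reactants: 18 (3R)-3,8-dimethyl-4-methylidenenon-7-en-1-ol
Product: 19 (7R)-9-iodo-2,7-dimethyl-6-methylidenenon-2-ene
Conditions: I2, PPh3, imidazole, CH2Cl2, 0 °C
Reagents that add atoms: iodine, II
Why: Appel iodination of the primary alcohol; the alkenes are inert under these buffered conditions.

**Step 11**
Reactants: 19 (7R)-9-iodo-2,7-dimethyl-6-methylidenenon-2-ene; 11 lithium acetylide–ethylenediamine complex
Product: 20 (5R)-5,10-dimethyl-6-methylideneundec-9-en-1-yne
Conditions: DMSO, 23 °C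
Reagents that add atoms: none
Why: SN2 alkylation of lithium acetylide by the primary iodide.

**Step 12**
Reactants: 20 (5R)-5,10-dimethyl-6-methylideneundec-9-en-1-yne; 21 oxirane (ethylene oxide)
Product: 24 (3E,7R)-4,7,12-trimethyl-8-methylidenetrideca-3,11-dien-1-ol, via alkenyldimethylalane 22 (not isolated), via lithium alkenylaluminate 23 (not isolated)
Conditions: AlMe3 (2.5 equiv), Cp2ZrCl2 (25 mol %), CH2Cl2, 23 °C; evaporate; n-BuLi, hexane–THF, −78 °C; then 21, −78 → 23 °C
Reagents that add atoms: trimethylaluminium, C[Al](C)C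
Why: Negishi methylalumination sets the E-trisubstituted alkene by syn addition, and the derived aluminate opens ethylene oxide with retention at the alkenyl carbon to give the E-homoallylic alcohol.

**Step 13**
Reactants: 24 (3E,7R)-4,7,12-trimethyl-8-methylidenetrideca-3,11-dien-1-ol
Product: 25 2-[(2R,3R)-3-methyl-3-[(3R)-3,8-dimethyl-4-methylidenenon-7-en-1-yl]oxiran-2-yl]ethan-1-ol
Conditions: VO(OiPr)3 (2 mol %), (R,R)-bishydroxamic acid ligand [N,N′-dihydroxy-N,N′-bis(2,2-diarylacetyl)-(1R,2R)-cyclohexane-1,2-diamine] (4 mol %), cumene hydroperoxide (1.5 equiv), toluene, 23 °C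
Reagents that add atoms: cumene hydroperoxide, CC(C)(OO)c1ccccc1
Why: Hydroxyl-directed vanadium/chiral bishydroxamic acid epoxidation of a homoallylic alcohol delivers oxygen only to the alkene held next to the bound alkoxide; syn addition to the E-alkene with ligand-controlled face selection gives the (2R,3R) oxirane, the only ring.

**Step 14**
Reactants: 25 2-[(2R,3R)-3-methyl-3-[(3R)-3,8-dimethyl-4-methylidenenon-7-en-1-yl]oxiran-2-yl]ethan-1-ol
Product: 26 (2R,3R)-3-(2-iodoethyl)-2-methyl-2-[(3R)-3,8-dimethyl-4-methylidenenon-7-en-1-yl]oxirane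
Conditions: I2, PPh3, imidazole, CH2Cl2, 0 °C, 20 min
Reagents that add atoms: iodine, II
Why: Appel iodination with imidazole buffering converts the primary alcohol without opening the trisubstituted epoxide when kept cold and short.

**Step 15**
Reactants: 14 (1E,5R,9S)-1-iodo-2,5,9,10-tetramethyl-6-methylideneundeca-1,10-diene; 26 (2R,3R)-3-(2-iodoethyl)-2-methyl-2-[(3R)-3,8-dimethyl-4-methylidenenon-7-en-1-yl]oxirane
Product: 27 (2R,3R)-2-methyl-2-[(3R)-3,8-dimethyl-4-methylidenenon-7-en-1-yl]-3-[(3E,7R,11S)-4,7,11,12-tetramethyl-8-methylidenetrideca-3,12-dien-1-yl]oxirane (CNP0279512.1)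
Conditions: NiBr2(dme) (10 mol %), 4,4′-di-tert-butyl-2,2′-bipyridine (12 mol %), TDAE (1.6 equiv), NaI (25 mol %), DMA, 23 °C, 26 (1.4 equiv) added slowly
Reagents that add atoms: none
Why: Nickel-catalysed reductive cross-electrophile coupling in which the alkenyl iodide adds oxidatively to zerovalent nickel and the primary alkyl radical, formed from 26 by iodine-atom abstraction, is captured by the alkenylnickel, so reductive elimination forms the C–C bond with retention of E geometry. The radical sits two carbons from the oxirane and cannot open it, the organic reductant leaves no Lewis-acidic metal halide, and no stereocentre is touched.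

**Compound list**
1 | 3-methylideneoxolan-2-one (α-methylene-γ-butyrolactone) | C=C1CCOC1=O | starting material
2 | (3S)-3-methyloxolan-2-one | C[C@H]1CCOC1=O | intermediate
3 | lithium (3S)-3-methyl-4-oxopentan-1-olate (open form of the lactolate) | [Li+].[O-]CC[C@H](C)C(C)=O | intermediate
4 | (3S)-3,4-dimethylpent-4-en-1-ol | OCC[C@H](C)C(C)=C | intermediate
5 | (3S)-5-iodo-2,3-dimethylpent-1-ene | ICC[C@H](C)C(C)=C | intermediate
6 | (3R)-3-methyloxolan-2-one | C[C@@H]1CCOC1=O | intermediate
7 | [(3S)-3,4-dimethylpent-4-en-1-yl]lithium | [Li]CC[C@H](C)C(C)=C | intermediate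
8 | lithium (3R,7S)-3,7,8-trimethyl-4-oxonon-8-en-1-olate | [Li+].[O-]CC[C@@H](C)C(=O)CC[C@H](C)C(C)=C | intermediate
9 | (3R,7S)-3,7,8-trimethyl-4-methylidenenon-8-en-1-ol | OCC[C@@H](C)C(=C)CC[C@H](C)C(C)=C | intermediate
10 | (3S,7R)-9-iodo-2,3,7-trimethyl-6-methylidenenon-1-ene | ICC[C@@H](C)C(=C)CC[C@H](C)C(C)=C | intermediate
11 | lithium acetylide–ethylenediamine complex | [Li]C#C.NCCN | starting material
12 | (3S,7R)-2,3,7-trimethyl-6-methylideneundec-1-en-10-yne | C#CCC[C@@H](C)C(=C)CC[C@H](C)C(C)=C | intermediate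
13 | [(1E,5R,9S)-2,5,9,10-tetramethyl-6-methylideneundeca-1,10-dien-1-yl]dimethylalane | C[Al](C)/C=C(C)/CC[C@@H](C)C(=C)CC[C@H](C)C(C)=C | intermediate
14 | (1E,5R,9S)-1-iodo-2,5,9,10-tetramethyl-6-methylideneundeca-1,10-diene | I/C=C(C)/CC[C@@H](C)C(=C)CC[C@H](C)C(C)=C | intermediate
15 | 5-bromo-2-methylpent-2-ene | CC(C)=CCCBr | starting material
16 | (4-methylpent-3-en-1-yl)lithium | [Li]CCC=C(C)C | intermediate
17 | lithium (3R)-3,8-dimethyl-4-oxonon-7-en-1-olate | [Li+].[O-]CC[C@@H](C)C(=O)CCC=C(C)C | intermediate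
18 | (3R)-3,8-dimethyl-4-methylidenenon-7-en-1-ol | OCC[C@@H](C)C(=C)CCC=C(C)C | intermediate
19 | (7R)-9-iodo-2,7-dimethyl-6-methylidenenon-2-ene | ICC[C@@H](C)C(=C)CCC=C(C)C | intermediate
20 | (5R)-5,10-dimethyl-6-methylideneundec-9-en-1-yne | C#CCC[C@@H](C)C(=C)CCC=C(C)C | intermediate
21 | oxirane (ethylene oxide) | C1CO1 | starting material
22 | [(1E,5R)-2,5,10-trimethyl-6-methylideneundeca-1,9-dien-1-yl]dimethylalane | C[Al](C)/C=C(C)/CC[C@@H](C)C(=C)CCC=C(C)C | intermediate
23 | lithium butyl[(1E,5R)-2,5,10-trimethyl-6-methylideneundeca-1,9-dien-1-yl]dimethylaluminate | [Li+].CCCC[Al-](C)(C)/C=C(C)/CC[C@@H](C)C(=C)CCC=C(C)C | intermediate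
24 | (3E,7R)-4,7,12-trimethyl-8-methylidenetrideca-3,11-dien-1-ol | OCC/C=C(C)/CC[C@@H](C)C(=C)CCC=C(C)C | intermediate
25 | 2-[(2R,3R)-3-methyl-3-[(3R)-3,8-dimethyl-4-methylidenenon-7-en-1-yl]oxiran-2-yl]ethan-1-ol | OCC[C@H]1O[C@]1(C)CC[C@@H](C)C(=C)CCC=C(C)C | intermediate
26 | (2R,3R)-3-(2-iodoethyl)-2-methyl-2-[(3R)-3,8-dimethyl-4-methylidenenon-7-en-1-yl]oxirane | ICC[C@H]1O[C@]1(C)CC[C@@H](C)C(=C)CCC=C(C)C | intermediate
27 | (2R,3R)-2-methyl-2-[(3R)-3,8-dimethyl-4-methylidenenon-7-en-1-yl]-3-[(3E,7R,11S)-4,7,11,12-tetramethyl-8-methylidenetrideca-3,12-dien-1-yl]oxirane | C=C(CC[C@H](C)C(=C)C)[C@H](C)CC/C(C)=C/CC[C@H]1O[C@]1(C)CC[C@@H](C)C(=C)CCC=C(C)C | target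

**Totals**
Total step count: 15. Longest linear sequence: 8 steps (1, 2, 3, 5, 6, 7, 8, 15; the right-half line 4, 9, 10, 11, 12, 13, 14, 15 is equally long).

**Steps most likely to fail**

Step 15 (the radical coupling). The risks are epoxide opening, loss of E geometry at the alkenylnickel stage, and homodimerisation of either iodide. The fallback sets out from 14 and comes back at 27. Lithium–iodine exchange on 14 (t-BuLi, Et2O, −78 °C) gives [(1E,5R,9S)-2,5,9,10-tetramethyl-6-methylideneundeca-1,10-dien-1-yl]lithium F1, and MgBr2·OEt2 turns it into the alkenylmagnesium bromide F2. F2 is then coupled with 26 using Fe(acac)3 (5 mol %) and TMEDA in THF at −20 °C. This is a redox-neutral iron-catalysed alkenyl Grignard–alkyl iodide coupling in which the alkyl radical from 26 is still the C–C-forming species, but no external reductant is present and the reaction is over in minutes at low temperature.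

Step 13 (directed asymmetric epoxidation). The risks are modest enantioselectivity on a trisubstituted homoallylic alcohol, an unconfirmed facial sense, and acid-promoted cyclisation of the 3,4-epoxy alcohol to a tetrahydrofuran. The fallback sets out from 20 and comes back at 25. Methylalumination as in step 12 gives 22, which is quenched with paraformaldehyde to the allylic alcohol (2E,6R)-3,6,11-trimethyl-7-methylidenedodeca-2,10-dien-1-ol F3. Sharpless asymmetric epoxidation (Ti(OiPr)4, D-(−)-diethyl tartrate, t-BuOOH, 4 Å sieves, CH2Cl2, −20 °C), which is chemoselective for the allylic alcohol and of well-established facial sense, gives [(2R,3R)-3-methyl-3-[(3R)-3,8-dimethyl-4-methylidenenon-7-en-1-yl]oxiran-2-yl]methanol F4. Oxidation with SO3·pyridine, DMSO and i-Pr2NEt gives (2S,3R)-3-methyl-3-[(3R)-3,8-dimethyl-4-methylidenenon-7-en-1-yl]oxirane-2-carbaldehyde F5. Wittig methylenation gives (2R,3R)-3-ethenyl-2-methyl-2-[(3R)-3,8-dimethyl-4-methylidenenon-7-en-1-yl]oxirane F6. Hydroboration of the monosubstituted vinyl group with disiamylborane, followed by NaOH/H2O2, gives 25.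

Step 5 (the same one-flask operation is used in steps 2 and 9). The risks are double addition to the lactone and partial epimerisation of the α-methyl ketone under the basic ylide. The fallback sets out from 6, uses 5 as partner, and comes back at 9. MeLi opens 6 to (3R)-5-hydroxy-3-methylpentan-2-one F7, and TBSCl/imidazole gives (3R)-5-[(tert-butyldimethylsilyl)oxy]-3-methylpentan-2-one F8. Kinetic enolisation at the methyl group (LDA, −78 °C; PhNTf2) gives (3R)-5-[(tert-butyldimethylsilyl)oxy]-3-methylpent-1-en-2-yl trifluoromethanesulfonate F9 without touching the stereocentre. Nickel-catalysed reductive coupling of F9 with 5 (NiBr2(dme), 4,4′-di-tert-butyl-2,2′-bipyridine, Mn, DMA) forms the 1,1-disubstituted alkene directly as tert-butyldimethyl{[(3R,7S)-3,7,8-trimethyl-4-methylidenenon-8-en-1-yl]oxy}silane F10, and TBAF gives 9.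

**Further compounds**
F1 | step 15 | [(1E,5R,9S)-2,5,9,10-tetramethyl-6-methylideneundeca-1,10-dien-1-yl]lithium | [Li]/C=C(C)/CC[C@@H](C)C(=C)CC[C@H](C)C(C)=C
F2 | step 15 | [(1E,5R,9S)-2,5,9,10-tetramethyl-6-methylideneundeca-1,10-dien-1-yl]magnesium bromide | Br[Mg]/C=C(C)/CC[C@@H](C)C(=C)CC[C@H](C)C(C)=C
F3 | step 13 | (2E,6R)-3,6,11-trimethyl-7-methylidenedodeca-2,10-dien-1-ol | OC/C=C(C)/CC[C@@H](C)C(=C)CCC=C(C)C
F4 | step 13 | [(2R,3R)-3-methyl-3-[(3R)-3,8-dimethyl-4-methylidenenon-7-en-1-yl]oxiran-2-yl]methanol | OC[C@H]1O[C@]1(C)CC[C@@H](C)C(=C)CCC=C(C)C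
F5 | step 13 | (2S,3R)-3-methyl-3-[(3R)-3,8-dimethyl-4-methylidenenon-7-en-1-yl]oxirane-2-carbaldehyde | O=C[C@H]1O[C@]1(C)CC[C@@H](C)C(=C)CCC=C(C)C
F6 | step 13 | (2R,3R)-3-ethenyl-2-methyl-2-[(3R)-3,8-dimethyl-4-methylidenenon-7-en-1-yl]oxirane | C=C[C@H]1O[C@]1(C)CC[C@@H](C)C(=C)CCC=C(C)C
F7 | step 5 | (3R)-5-hydroxy-3-methylpentan-2-one | OCC[C@@H](C)C(C)=O
F8 | step 5 | (3R)-5-[(tert-butyldimethylsilyl)oxy]-3-methylpentan-2-one | CC(C)(C)[Si](C)(C)OCC[C@@H](C)C(C)=O
F9 | step 5 | (3R)-5-[(tert-butyldimethylsilyl)oxy]-3-methylpent-1-en-2-yl trifluoromethanesulfonate | CC(C)(C)[Si](C)(C)OCC[C@@H](C)C(=C)OS(=O)(=O)C(F)(F)F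
F10 | step 5 | tert-butyldimethyl{[(3R,7S)-3,7,8-trimethyl-4-methylidenenon-8-en-1-yl]oxy}silane | CC(C)(C)[Si](C)(C)OCC[C@@H](C)C(=C)CC[C@H](C)C(C)=C
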